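The cyclodeca-3,7-diene ring is opened between the ring methylene C-2 and the methyl-bearing alkene carbon C-3. The key step exploits the 1,2-relationship of that methylene to the ester-bearing carbinol C-1: C-2 and O-1 are carried as a terminal epoxide, C-3 as an E-alkenyl bromide. Bromine–lithium exchange and BF3-promoted attack of the alkenyllithium on the epoxide CH2 close the ten-membered ring in one operation, keep both E-alkenes and the epoxide stereocentre, and release the C-1 hydroxyl exactly where the feruloyl group must go. The acyclic precursor, a silyl-protected anti,syn stereotriad ending in the epoxide, comes from an Evans syn-aldol, a Weinreb ketone synthesis and a 1,3-anti reduction.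

Key step: step 10

Assumption: 1, 8, 9 (sold as an aqueous solution, dried and distilled before use) and 21 are taken as catalogue compounds.
Numbering: ring atoms are C-1 (ester carbinol), C-2 (CH2), C-3=C-4, C-5, C-6, C-7=C-8, C-9 (free carbinol), C-10 (isopropyl-bearing). Open-chain compounds 15 to 19 use undecane numbering, in which chain C-1 becomes ring C-2, chain C-2 ring C-1, chain C-4 ring C-9 and chain C-10 ring C-3.

Step 1
Reactants: 1 pent-3-yn-1-ol
Product: 3 (E)-4-bromopent-3-en-1-ol, via alkenylzirconocene 2 (not isolated)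
Conditions: Cp2Zr(H)Cl (3.0 equiv), THF, 25 → 45 °C; then NBS (1.2 equiv), 0 °C
Reagents that add atoms: N-bromosuccinimide (NBS), O=C1CCC(=O)N1Br
Why: Hydrozirconation–bromination: once the hydroxyl is capped as a zirconium alkoxide, Zr–H adds syn across the alkyne and excess reagent equilibrates the alkenylzirconocenes toward zirconium on the less hindered methyl-bearing carbon, so that bromodezirconation with retention should give the E-alkenyl bromide.

Step 2
Reactants: 3 (E)-4-bromopent-3-en-1-ol
Product: 4 (E)-4-bromopent-3-en-1-yl 4-methylbenzenesulfonate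
Conditions: TsCl (1.2 equiv), Et3N (1.5 equiv), DMAP (5 mol %), CH2Cl2, 0 °C → rt
Reagents that add atoms: 4-toluenesulfonyl chloride (TsCl), Cc1ccc(cc1)S(=O)(=O)Cl
Why: Sulfonylation (tosylate formation) of the primary alcohol turns the carbinol carbon into an SN2 electrophile and leaves the alkenyl bromide untouched.

Step 3
Reactants: 4 (E)-4-bromopent-3-en-1-yl 4-methylbenzenesulfonate
Product: 5 (E)-6-bromohept-5-en-1-yne
Conditions: LiC≡CH·H2NCH2CH2NH2 (1.5 equiv), DMSO, 15 °C → rt
Reagents that add atoms: lithium acetylide–ethylenediamine complex, [Li]C#C.NCCN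
Why: SN2 alkylation of acetylide by the primary tosylate in a dipolar aprotic solvent installs the terminal alkyne, while the alkenyl bromide, whose vinylic hydrogen is cis to bromine, resists elimination.

Step 4
Reactants: 5 (E)-6-bromohept-5-en-1-yne
Product: 7 (1E,5E)-6-bromo-1-iodo-2-methylhepta-1,5-diene, via alkenylalane 6 (not isolated)
Conditions: AlMe3 (2.0 equiv), Cp2ZrCl2 (0.25 equiv), CH2Cl2, 0 °C → rt; then I2 (1.2 equiv), THF, −30 → 0 °C
Reagents that add atoms: trimethylaluminium, C[Al](C)C; iodine, II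
Why: Zirconium-catalysed carboalumination (Negishi) adds methyl and aluminium syn across the terminal alkyne with aluminium on the terminal carbon, and iodinolysis with retention should give the E-trisubstituted alkenyl iodide without touching the alkenyl bromide.

Step 5
Reactants: 8 (4R)-4-benzyl-3-(3-methylbutanoyl)-1,3-oxazolidin-2-one; 9 chloroacetaldehyde
Product: 11 (4R)-4-benzyl-3-[(2R,3R)-4-chloro-3-hydroxy-2-(propan-2-yl)butanoyl]-1,3-oxazolidin-2-one, via boron enolate 10 (not isolated)
Conditions: Bu2BOTf (1.1 equiv), i-Pr2NEt (1.3 equiv), CH2Cl2, 0 °C; then 9 (anhydrous, 1.5 equiv), −78 → 0 °C; pH 7 buffer (NaH2PO4/Na2HPO4), MeOH, H2O2, 0 °C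
Reagents that add atoms: none
Why: Evans syn-aldol: the Z-boron enolate adds through a Zimmerman–Traxler chair on the face away from the benzyl group of the (R)-auxiliary, which sets both new stereocentres (2R,3R, hydroxyl and isopropyl syn).

Step 6
Reactants: 11 (the aldol adduct)
Product: 12 (2R,3R)-4-chloro-3-hydroxy-N-methoxy-N-methyl-2-(propan-2-yl)butanamide
Conditions: MeNHOMe·HCl (3 equiv), AlMe3 (3 equiv), CH2Cl2, −15 → 0 °C; aqueous potassium sodium tartrate
Reagents that add atoms: N,O-dimethylhydroxylamine hydrochloride, CNOC.Cl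
Why: Weinreb amide formation by aluminium-amide transamination, assisted by chelation of the free β-hydroxyl, removes the auxiliary under conditions that should not epimerise the α-centre.

Step 7
Reactants: 12 (the Weinreb amide); 7 (1E,5E)-6-bromo-1-iodo-2-methylhepta-1,5-diene
Product: 15 (2R,3R,5E,9E)-10-bromo-1-chloro-2-hydroxy-6-methyl-3-(propan-2-yl)undeca-5,9-dien-4-one, via alkenyllithium 13 (not isolated), via magnesium alkoxide 14 (not isolated)
Conditions: 7 (1.3 equiv), t-BuLi (2.6 equiv), Et2O, −78 °C; 12, i-PrMgCl (1.05 equiv), THF, −40 °C; combine at −78 °C, warm to −30 °C; sat. NH4Cl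
Reagents that add atoms: none
Why: Weinreb ketone synthesis: iodine–lithium exchange is far faster than bromine–lithium exchange and retains the alkene geometry, and the alkenyllithium adds once to the amide (hydroxyl masked as its magnesium alkoxide) to a chelated tetrahedral intermediate that releases the E-enone only on work-up.

Step 8
Reactants: 15 (the β-hydroxy enone)
Product: 16 (2R,3S,4S,5E,9E)-10-bromo-1-chloro-6-methyl-3-(propan-2-yl)undeca-5,9-diene-2,4-diol
Conditions: Me4NBH(OAc)3 (5 equiv), MeCN/AcOH (1:1), −30 °C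
Reagents that add atoms: none
Why: Evans–Saksena reduction: the β-hydroxyl binds boron and hydride is delivered intramolecularly through a chair-like transition state, which should set the new C-4 carbinol 1,3-anti to the directing hydroxyl (4S).

Step 9
Reactants: 16 (the chlorohydrin diol)
Product: 18 tert-butyl({(3R,4S,5E,9E)-10-bromo-2,6-dimethyl-3-[(2R)-oxiran-2-yl]undeca-5,9-dien-4-yl}oxy)dimethylsilane, via epoxy alcohol 17 (not isolated)
Conditions: NaH (2.3 equiv), THF, 0 °C; then TBSCl (1.3 equiv), 0 °C → rt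
Reagents that add atoms: tert-butyldimethylsilyl chloride (TBSCl), CC(C)(C)[Si](C)(C)Cl
Why: Williamson-type 3-exo-tet closure of the chlorohydrin alkoxide gives the terminal epoxide without touching the C–O stereocentre, and the remaining secondary alkoxide is silylated in the same flask (silyl ether formation).

Step 10
Reactants: 18 (the epoxy alkenyl bromide)
Product: 20 (1S,3E,7E,9S,10R)-9-{[tert-butyl(dimethyl)silyl]oxy}-3,7-dimethyl-10-(propan-2-yl)cyclodeca-3,7-dien-1-ol, via alkenyllithium 19 (not isolated)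
Conditions: t-BuLi (2.1 equiv), rigorously dried Et2O (1 mM), −78 °C; then BF3·OEt2 (1.5 equiv), −78 °C; Et3N, then aq. NaHCO3
Reagents that add atoms: none
Why: Bromine–lithium exchange with two equivalents of t-BuLi gives the configurationally stable (E)-alkenyllithium 19 with retention, and BF3·OEt2 then activates the terminal epoxide so that the carbanion attacks its unsubstituted CH2 carbon in an SN2 opening that forms the C-2–C-3 bond. The closest known reaction type is the BF3-promoted opening of terminal epoxides by alkenyllithiums to homoallylic alcohols, together with carbanion–epoxide closures of ten-membered germacrane rings from farnesyl-type chains. The one ring closed is the cyclodeca-3,7-diene, formed in an anionic endo mode with respect to the epoxide (attack at the distal carbon, both epoxide carbons end in the ring, oxygen stays on C-1 as the free hydroxyl). No new stereocentre is created: the C–O bond of the epoxide stereocentre is never broken, so C-1 keeps its configuration, and both alkene geometries are carried over unchanged. The step needs attack at the terminal epoxide carbon, secured by the SN2 preference for the unsubstituted CH2, and cyclisation in preference to oligomerisation, secured by millimolar dilution, by the speed of the BF3-promoted opening at −78 °C and by the two E-trisubstituted alkenes, which fold the chain much as in the biosynthetic farnesyl-to-germacrane closure. Polar conditions are chosen on purpose, because a radical at C-2 would be drawn into 5-exo cyclisation onto the C-7=C-8 alkene.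

Step 11
Reactants: 21 (E)-ferulic acid
Product: 23 (E)-3-{4-[tert-butyl(dimethyl)silyl]oxy-3-methoxyphenyl}prop-2-enoic acid, via silyl ester 22 (not isolated)
Conditions: TBSCl (2.5 equiv), imidazole (5 equiv), DMF, rt; then K2CO3 (0.1 equiv), MeOH/THF/H2O, 0 °C; acidify to pH 4
Reagents that add atoms: tert-butyldimethylsilyl chloride (TBSCl), CC(C)(C)[Si](C)(C)Cl
Why: Silylation of both acidic hydroxyls followed by selective solvolysis of the labile silyl ester should leave the phenol as its TBS ether and free the carboxylic acid.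

Step 12
Reactants: 20 (the cyclodecadienol); 23 (the O-TBS ferulic acid)
Product: 24 (1S,3E,7E,9S,10R)-9-{[tert-butyl(dimethyl)silyl]oxy}-3,7-dimethyl-10-(propan-2-yl)cyclodeca-3,7-dien-1-yl (2E)-3-{4-[tert-butyl(dimethyl)silyl]oxy-3-methoxyphenyl}prop-2-enoate
Conditions: DCC (1.5 equiv), DMAP (0.5 equiv), CH2Cl2, 0 °C → rt
Reagents that add atoms: none
Why: Steglich esterification: carbodiimide activation and DMAP acyl transfer acylate the only free hydroxyl with retention at C-1.

Step 13
Reactants: 24 (the bis-silyl ester)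
Product: 25 (1S,3E,7E,9S,10S)-9-hydroxy-3,7-dimethyl-10-(propan-2-yl)cyclodeca-3,7-dien-1-yl (2E)-3-(4-hydroxy-3-methoxyphenyl)prop-2-enoate (target)
Conditions: TBAF (3 equiv), AcOH (3 equiv), THF, 0 °C → rt
Reagents that add atoms: none
Why: Fluoride-mediated desilylation cleaves the aryl and the secondary alkyl silyl ether, with acetic acid buffering to suppress 1,3-acyl migration and acid- or base-induced reactions of the cyclodecadiene.

Compound list
1 | pent-3-yn-1-ol | CC#CCCO | starting material
2 | O-zirconated (E)-alkenylzirconocene chloride from 1 (zirconium on C-4, trans to the chain) | Cl[Zr](C1C=CC=C1)(C1C=CC=C1)OCC/C=C(C)/[Zr](Cl)(C1C=CC=C1)C1C=CC=C1 | intermediate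
3 | (E)-4-bromopent-3-en-1-ol | OCC/C=C(C)/Br | intermediate
4 | (E)-4-bromopent-3-en-1-yl 4-methylbenzenesulfonate | Cc1ccc(cc1)S(=O)(=O)OCC/C=C(C)/Br | intermediate
5 | (E)-6-bromohept-5-en-1-yne | C#CCC/C=C(C)/Br | intermediate
6 | [(1E,5E)-6-bromo-2-methylhepta-1,5-dien-1-yl]dimethylaluminium | C[Al](C)/C=C(C)/CC/C=C(C)/Br | intermediate
7 | (1E,5E)-6-bromo-1-iodo-2-methylhepta-1,5-diene | I/C=C(C)/CC/C=C(C)/Br | intermediate
8 | (4R)-4-benzyl-3-(3-methylbutanoyl)-1,3-oxazolidin-2-one | CC(C)CC(=O)N1[C@H](Cc2ccccc2)COC1=O | starting material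
9 | chloroacetaldehyde | ClCC=O | starting material
10 | Z-dibutylboron enolate of 8 | CC(C)/C=C(\OB(CCCC)CCCC)N1[C@H](Cc2ccccc2)COC1=O | intermediate
11 | (4R)-4-benzyl-3-[(2R,3R)-4-chloro-3-hydroxy-2-(propan-2-yl)butanoyl]-1,3-oxazolidin-2-one | ClC[C@H](O)[C@@H](C(C)C)C(=O)N1[C@H](Cc2ccccc2)COC1=O | intermediate
12 | (2R,3R)-4-chloro-3-hydroxy-N-methoxy-N-methyl-2-(propan-2-yl)butanamide | ClC[C@H](O)[C@@H](C(C)C)C(=O)N(C)OC | intermediate
13 | [(1E,5E)-6-bromo-2-methylhepta-1,5-dien-1-yl]lithium | [Li]/C=C(C)/CC/C=C(C)/Br | intermediate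
14 | chloromagnesium alkoxide of 12 | ClC[C@H](O[Mg]Cl)[C@@H](C(C)C)C(=O)N(C)OC | intermediate
15 | (2R,3R,5E,9E)-10-bromo-1-chloro-2-hydroxy-6-methyl-3-(propan-2-yl)undeca-5,9-dien-4-one | ClC[C@H](O)[C@@H](C(C)C)C(=O)/C=C(C)/CC/C=C(C)/Br | intermediate
16 | (2R,3S,4S,5E,9E)-10-bromo-1-chloro-6-methyl-3-(propan-2-yl)undeca-5,9-diene-2,4-diol | ClC[C@H](O)[C@@H](C(C)C)[C@@H](O)/C=C(C)/CC/C=C(C)/Br | intermediate
17 | (3S,4S,5E,9E)-10-bromo-2,6-dimethyl-3-[(2R)-oxiran-2-yl]undeca-5,9-dien-4-ol (formed as its sodium alkoxide) | C1O[C@@H]1[C@@H](C(C)C)[C@@H](O)/C=C(C)/CC/C=C(C)/Br | intermediate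
18 | tert-butyl({(3R,4S,5E,9E)-10-bromo-2,6-dimethyl-3-[(2R)-oxiran-2-yl]undeca-5,9-dien-4-yl}oxy)dimethylsilane | C1O[C@@H]1[C@@H](C(C)C)[C@@H](O[Si](C)(C)C(C)(C)C)/C=C(C)/CC/C=C(C)/Br | intermediate
19 | (E)-alkenyllithium from 18 (lithium in place of bromine) | C1O[C@@H]1[C@@H](C(C)C)[C@@H](O[Si](C)(C)C(C)(C)C)/C=C(C)/CC/C=C(C)/[Li] | intermediate
20 | (1S,3E,7E,9S,10R)-9-{[tert-butyl(dimethyl)silyl]oxy}-3,7-dimethyl-10-(propan-2-yl)cyclodeca-3,7-dien-1-ol | O[C@H]1C/C(C)=C/CC/C(C)=C/[C@H](O[Si](C)(C)C(C)(C)C)[C@@H]1C(C)C | intermediate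
21 | (E)-ferulic acid, (2E)-3-(4-hydroxy-3-methoxyphenyl)prop-2-enoic acid | COc1cc(/C=C/C(=O)O)ccc1O | starting material
22 | tert-butyldimethylsilyl (2E)-3-{4-[tert-butyl(dimethyl)silyl]oxy-3-methoxyphenyl}prop-2-enoate | COc1cc(/C=C/C(=O)O[Si](C)(C)C(C)(C)C)ccc1O[Si](C)(C)C(C)(C)C | intermediate
23 | (2E)-3-{4-[tert-butyl(dimethyl)silyl]oxy-3-methoxyphenyl}prop-2-enoic acid | COc1cc(/C=C/C(=O)O)ccc1O[Si](C)(C)C(C)(C)C | intermediate
24 | (1S,3E,7E,9S,10R)-9-{[tert-butyl(dimethyl)silyl]oxy}-3,7-dimethyl-10-(propan-2-yl)cyclodeca-3,7-dien-1-yl (2E)-3-{4-[tert-butyl(dimethyl)silyl]oxy-3-methoxyphenyl}prop-2-enoate | COc1cc(/C=C/C(=O)O[C@H]2C/C(C)=C/CC/C(C)=C/[C@H](O[Si](C)(C)C(C)(C)C)[C@@H]2C(C)C)ccc1O[Si](C)(C)C(C)(C)C | intermediate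
25 | (1S,3E,7E,9S,10S)-9-hydroxy-3,7-dimethyl-10-(propan-2-yl)cyclodeca-3,7-dien-1-yl (2E)-3-(4-hydroxy-3-methoxyphenyl)prop-2-enoate | COc1cc(/C=C/C(=O)O[C@H]2C/C(C)=C/CC/C(C)=C/[C@H](O)[C@@H]2C(C)C)ccc1O | target

Total step count: 13. Longest linear sequence: 10 steps (1, 2, 3, 4, 7, 8, 9, 10, 12, 13).

Steps most likely to fail

Step 10. Intermolecular epoxide opening (oligomerisation) may outrun ring closure, the very dilute alkenyllithium may be quenched by adventitious protons, or the Lewis acid may ionise the allylic silyl ether. The fallback sets out from 18 and comes back at 20. The epoxide of 18 would be opened at its terminal carbon by a copper–boryl species (B2pin2, CuCl/Xantphos, KOt-Bu, MeOH, THF, rt) to give the β-hydroxyalkyl pinacol boronate F1. An intramolecular Suzuki–Miyaura coupling of F1 with its own alkenyl bromide (Pd(OAc)2/SPhos, K3PO4, THF/H2O, 60 °C, syringe-pump addition) would then form the same C-2–C-3 bond on palladium, without an organolithium or a Lewis acid, and give 20.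

Step 7. Bromine–lithium exchange may compete with iodine–lithium exchange, the hindered amide may be enolised instead of attacked, or the chlorohydrin alkoxide may close during warming. The fallback sets out from 12 and comes back at 15. Amide 12 would be silylated (TESCl, imidazole, DMF) to the triethylsilyl ether F2 and reduced (i-Bu2AlH, THF, −78 °C) to the aldehyde F3. A Nozaki–Hiyama–Kishi coupling of F3 with 7 (CrCl2, NiCl2 cat., DMSO/THF), in which only the alkenyl iodide is activated, would give the allylic alcohols F4 as a mixture of epimers at the new carbinol. Oxidation (Dess–Martin periodinane) to the enone F5 and removal of the silyl group (HF·pyridine, THF) would return to 15.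

Step 9. The C-4 alkoxide may attack the chloromethyl carbon and form a five-membered ether in competition with epoxide closure. The fallback sets out from 15, replaces steps 8 and 9, and comes back at 18. An Evans–Tishchenko reduction of 15 (SmI2 cat., acetaldehyde, THF, −10 °C) would set the same 1,3-anti C-4 carbinol while leaving the C-2 oxygen acylated, giving the hydroxy acetate F6. Silylation of the only free hydroxyl (TBSOTf, 2,6-lutidine, CH2Cl2, −78 °C) would give the silyl ether F7. Methanolysis of the acetate (K2CO3, MeOH, 0 °C) would free the chlorohydrin alkoxide with no competing alkoxide present, and its closure would give 18.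

Further compounds
F1 | step 10 | (2S,3R,4S,5E,9E)-10-bromo-4-{[tert-butyl(dimethyl)silyl]oxy}-6-methyl-3-(propan-2-yl)-1-(4,4,5,5-tetramethyl-1,3,2-dioxaborolan-2-yl)undeca-5,9-dien-2-ol | CC1(C)OB(C[C@H](O)[C@@H](C(C)C)[C@@H](O[Si](C)(C)C(C)(C)C)/C=C(C)/CC/C=C(C)/Br)OC1(C)C
F2 | step 7 | (2R,3R)-4-chloro-N-methoxy-N-methyl-2-(propan-2-yl)-3-(triethylsilyloxy)butanamide | ClC[C@H](O[Si](CC)(CC)CC)[C@@H](C(C)C)C(=O)N(C)OC
F3 | step 7 | (2R,3R)-4-chloro-2-(propan-2-yl)-3-(triethylsilyloxy)butanal | ClC[C@H](O[Si](CC)(CC)CC)[C@@H](C(C)C)C=O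
F4 | step 7 | (2R,3S,4RS,5E,9E)-10-bromo-1-chloro-6-methyl-3-(propan-2-yl)-2-(triethylsilyloxy)undeca-5,9-dien-4-ol | ClC[C@H](O[Si](CC)(CC)CC)[C@@H](C(C)C)C(O)/C=C(C)/CC/C=C(C)/Br
F5 | step 7 | (2R,3R,5E,9E)-10-bromo-1-chloro-6-methyl-3-(propan-2-yl)-2-(triethylsilyloxy)undeca-5,9-dien-4-one | ClC[C@H](O[Si](CC)(CC)CC)[C@@H](C(C)C)C(=O)/C=C(C)/CC/C=C(C)/Br
F6 | step 9 | (2R,3S,4S,5E,9E)-10-bromo-1-chloro-4-hydroxy-6-methyl-3-(propan-2-yl)undeca-5,9-dien-2-yl acetate | ClC[C@H](OC(C)=O)[C@@H](C(C)C)[C@@H](O)/C=C(C)/CC/C=C(C)/Br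
F7 | step 9 | (2R,3R,4S,5E,9E)-10-bromo-4-{[tert-butyl(dimethyl)silyl]oxy}-1-chloro-6-methyl-3-(propan-2-yl)undeca-5,9-dien-2-yl acetate | ClC[C@H](OC(C)=O)[C@@H](C(C)C)[C@@H](O[Si](C)(C)C(C)(C)C)/C=C(C)/CC/C=C(C)/Br
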